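**Plan**
1. The retrosynthesis first cuts the two bonds from the quinone methide carbon to its 4-hydroxyphenyl rings (an ester plus two equivalents of one aryllithium), then the C6–C(sp) bond of ring A (Sonogashira coupling of an aryl triflate).
2. What remains is a 6-arylsalicylate. Ring A (the central benzene: C1 methide carbon, C2 4-hydroxyphenyl, C3/C4 H, C5 CH2OH, C6 arylethynyl) carries the ester carbon on C1, an oxygen on C6 and CH2O on C5, which is the pattern of a folded β-keto ester.
3. Ring A is therefore cut at C4–C5 and C1–C2 into an acetoacetate-derived 1,3-bis(silyloxy)diene (C1, C6, C5 and both side-chain carbons) and a formylated 4-hydroxyacetophenone (C2, C3, C4 and the C2 aryl ring).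
4. Forward: the diene (five steps) and the silyloxy enone (three steps) are made separately and joined by TiCl4, which closes ring A, the only ring built. The four outer rings are bought (one as 4-hydroxyacetophenone, three as 4-bromophenol).
5. Triflation, alkynylation at C6, double aryl addition at the C1 ester and fluoride/acid treatment then give the quinone methide.
6. Stereochemistry: the target has no stereocentre and no stereogenic double bond (the quinoid ring is symmetric), so nothing has to be controlled.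

Key step: step 9

Remark: TBDPS = tert-butyldiphenylsilyl, TIPS = triisopropylsilyl. The mono(silyl enol ether) of the diene branch is written as its E isomer and the silyloxy enone as its Z isomer. Either isomer or a mixture should serve, because the first double bond is relocated in the following step and TiCl4 equilibrates the enone geometry in the key step.

**Step 1**
Reactants: 1 methyl acetoacetate; 2 benzyl chloromethyl ether
Product: 3 methyl 5-(benzyloxy)-3-oxopentanoate
Conditions: NaH, THF, 0 °C; n-BuLi, 0 °C; 2, −78 → 0 °C; 1 M HCl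
Reagents that add atoms: none
Why: γ-Alkylation of the acetoacetate dianion, whose terminal carbanion is its most nucleophilic site, with a very reactive α-chloro ether should attach the future CH2O carbon of ring A C5 at the γ-carbon only.

**Step 2**
Reactants: 3 methyl 5-(benzyloxy)-3-oxopentanoate
Product: 4 methyl 5-hydroxy-3-oxopentanoate
Conditions: H2 (1 atm), 10% Pd/C, EtOAc, 20 °C
Reagents that add atoms: none
Why: Benzyl ether hydrogenolysis over palladium on carbon leaves the β-keto ester untouched at atmospheric pressure, and the neutral medium should keep the hydroxy keto ester from lactonising if it is used crude at once.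

**Step 3**
Reactants: 4 methyl 5-hydroxy-3-oxopentanoate
Product: 5 methyl 5-(tert-butyldiphenylsilyloxy)-3-oxopentanoate
Conditions: TBDPSCl, imidazole, CH2Cl2, 0 → 20 °C
Reagents that add atoms: tert-butylchlorodiphenylsilane, CC(C)(C)[Si](Cl)(c1ccccc1)c1ccccc1
Why: Imidazole-promoted silylation of a primary alcohol is standard, and the bulky chlorosilane should not silylate the β-keto ester enol under these conditions.

**Step 4**
Reactants: 5 methyl 5-(tert-butyldiphenylsilyloxy)-3-oxopentanoate
Product: 6 methyl (E)-5-(tert-butyldiphenylsilyloxy)-3-(trimethylsilyloxy)pent-2-enoate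
Conditions: Me3SiCl, Et3N, toluene, 20 °C
Reagents that add atoms: chlorotrimethylsilane, C[Si](C)(C)Cl
Why: O-Silylation of the β-keto ester enol with Me3SiCl/Et3N is the usual first stage of making 1,3-bis(silyloxy)dienes and is compatible with the TBDPS ether.

**Step 5**
Reactants: 6 methyl (E)-5-(tert-butyldiphenylsilyloxy)-3-(trimethylsilyloxy)pent-2-enoate
Product: 7 (1Z,3Z)-5-(tert-butyldiphenylsilyloxy)-1-methoxy-1,3-bis(trimethylsilyloxy)penta-1,3-diene
Conditions: LiN(i-Pr)2, THF, −78 °C; Me3SiCl, −78 → 20 °C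
Reagents that add atoms: chlorotrimethylsilane, C[Si](C)(C)Cl
Why: Kinetic γ-deprotonation of the silyloxy enoate and O-silylation of the ester dienolate give the diene, and at −78 °C trapping by Me3SiCl should outrun β-elimination of the silyloxide.

**Step 6**
Reactants: 8 4-hydroxyacetophenone
Product: 9 1-[4-(triisopropylsilyloxy)phenyl]ethanone
Conditions: TIPSCl, imidazole, DMF, 20 °C
Reagents that add atoms: chlorotriisopropylsilane, CC(C)[Si](Cl)(C(C)C)C(C)C
Why: Standard phenol silylation; TIPS is chosen because, among the common aryl silyl ethers, it best withstands the bases, TiCl4 and organolithiums used later.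

**Step 7**
Reactants: 9 1-[4-(triisopropylsilyloxy)phenyl]ethanone; 10 ethyl formate
Product: 11 (Z)-3-hydroxy-1-[4-(triisopropylsilyloxy)phenyl]prop-2-en-1-one
Conditions: LiN(SiMe3)2, THF, −78 °C; 10, −78 → 0 °C; AcOH
Reagents that add atoms: none
Why: Crossed Claisen condensation of the preformed lithium enolate with ethyl formate is driven by formation of the chelated lithium salt of the formyl ketone, and the cold lithium-based medium should spare the aryl TIPS ether.

**Step 8**
Reactants: 11 (Z)-3-hydroxy-1-[4-(triisopropylsilyloxy)phenyl]prop-2-en-1-one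
Product: 12 (Z)-1-[4-(triisopropylsilyloxy)phenyl]-3-(trimethylsilyloxy)prop-2-en-1-one
Conditions: Me3SiCl, Et3N, toluene, 20 °C
Reagents that add atoms: chlorotrimethylsilane, C[Si](C)(C)Cl
Why: The enol oxygen of a hydroxymethylene ketone is silylated readily by Me3SiCl/Et3N, giving the 3-silyloxy enone as a masked 1,3-dielectrophile.

**Step 9**
Reactants: 7 (1Z,3Z)-5-(tert-butyldiphenylsilyloxy)-1-methoxy-1,3-bis(trimethylsilyloxy)penta-1,3-diene; 12 (Z)-1-[4-(triisopropylsilyloxy)phenyl]-3-(trimethylsilyloxy)prop-2-en-1-one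
Product: 15 methyl 3-[(tert-butyldiphenylsilyloxy)methyl]-2-hydroxy-6-[4-(triisopropylsilyloxy)phenyl]benzoate, via open-chain enone adduct 13 (not isolated), via cyclic aldol 14 (not isolated)
Conditions: TiCl4 (1.1 equiv), CH2Cl2, −78 → 20 °C; ice-water
Reagents that add atoms: none
Why: TiCl4 activates the enone 12 at its ketone oxygen, and the terminal diene carbon of 7 (ring A C5), its most nucleophilic site, adds in Mukaiyama–Michael fashion to the silyloxy-bearing CH (C4); loss of trimethylsilanolate then gives the open-chain enone 13 with the C4–C5 bond formed. The surviving silyl ketene acetal carbon (C1) attacks the activated aryl ketone (C2) in an intramolecular Mukaiyama aldol reaction to give 14 with the C1–C2 bond formed, and loss of water followed by enolisation should deliver the arene 15 without any oxidant. The closest known reaction type is the TiCl4-mediated formal [3+3] cyclocondensation of 1,3-bis(silyloxy)-1,3-dienes with 3-silyloxy-2-en-1-ones to salicylates, which accepts substituents at the diene terminus. Ring A closes by a favoured 6-(enolexo)-exo-trig aldol (6-(enolendo)-exo-trig if the β-keto ester reacts through its ketone enolate), which needs the Z enone that TiCl4 equilibration makes available. No stereocentre survives, since the centre at ring A C5 in 13 and the three centres of 14 are erased on aromatisation. The step needs regioselectivity (diene terminus to C4, not to the ketone carbon C2), which is secured because C4 is an unhindered vinylogous silyl ester carbon while the ketone is hindered and deactivated by the electron-rich 4-silyloxyphenyl ring, and because the terminal diene carbon is far more nucleophilic than the central one.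

**Step 10**
Reactants: 16 4-bromophenol
Product: 17 (4-bromophenoxy)triisopropylsilane
Conditions: TIPSCl, imidazole, DMF, 20 °C
Reagents that add atoms: chlorotriisopropylsilane, CC(C)[Si](Cl)(C(C)C)C(C)C
Why: Standard phenol silylation gives one protected bromoarene that serves both as the alkyne precursor and as the aryllithium precursor.

**Step 11**
Reactants: 17 (4-bromophenoxy)triisopropylsilane; 18 ethynyltrimethylsilane
Product: 19 triisopropyl{4-[(trimethylsilyl)ethynyl]phenoxy}silane
Conditions: PdCl2(PhCN)2 (cat.), [HP(t-Bu)3]BF4 (cat.), CuI (cat.), i-Pr2NH, dioxane, 20 °C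
Reagents that add atoms: none
Why: Sonogashira coupling in which the bulky electron-rich phosphine lets the electron-rich aryl bromide undergo oxidative addition at room temperature.

**Step 12**
Reactants: 19 triisopropyl{4-[(trimethylsilyl)ethynyl]phenoxy}silane
Product: 20 (4-ethynylphenoxy)triisopropylsilane
Conditions: K2CO3 (0.1 equiv), MeOH/THF, 0 °C
Reagents that add atoms: none
Why: Methanolysis of the C(sp)–SiMe3 bond under catalytic carbonate is much faster than cleavage of the hindered aryl TIPS ether, so the terminal alkyne should be freed selectively.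

**Step 13**
Reactants: 15 methyl 3-[(tert-butyldiphenylsilyloxy)methyl]-2-hydroxy-6-[4-(triisopropylsilyloxy)phenyl]benzoate
Product: 21 methyl 3-[(tert-butyldiphenylsilyloxy)methyl]-6-[4-(triisopropylsilyloxy)phenyl]-2-(trifluoromethylsulfonyloxy)benzoate
Conditions: Tf2O, pyridine, CH2Cl2, −78 → 0 °C
Reagents that add atoms: trifluoromethanesulfonic anhydride, O=S(=O)(OS(=O)(=O)C(F)(F)F)C(F)(F)F
Why: Triflation of salicylate phenols with Tf2O/pyridine is routine, and the weakly basic medium should not provoke silyl migration from the neighbouring CH2O group to the phenol oxygen.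

**Step 14**
Reactants: 21 methyl 3-[(tert-butyldiphenylsilyloxy)methyl]-6-[4-(triisopropylsilyloxy)phenyl]-2-(trifluoromethylsulfonyloxy)benzoate; 20 (4-ethynylphenoxy)triisopropylsilane
Product: 22 methyl 3-[(tert-butyldiphenylsilyloxy)methyl]-6-[4-(triisopropylsilyloxy)phenyl]-2-{[4-(triisopropylsilyloxy)phenyl]ethynyl}benzoate
Conditions: Pd(PPh3)4 (cat.), CuI (cat.), n-Bu4NI (cat.), Et3N, DMF, 70 °C
Reagents that add atoms: none
Why: Sonogashira coupling of a salicylate-derived triflate, in which the ortho ester accelerates oxidative addition of zerovalent palladium into the C–OTf bond and the slim copper acetylide tolerates the two ortho substituents.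

**Step 15**
Reactants: 22 methyl 3-[(tert-butyldiphenylsilyloxy)methyl]-6-[4-(triisopropylsilyloxy)phenyl]-2-{[4-(triisopropylsilyloxy)phenyl]ethynyl}benzoate; 17 (4-bromophenoxy)triisopropylsilane (two equivalents are consumed)
Product: 25 {3-[(tert-butyldiphenylsilyloxy)methyl]-6-[4-(triisopropylsilyloxy)phenyl]-2-{[4-(triisopropylsilyloxy)phenyl]ethynyl}phenyl}bis[4-(triisopropylsilyloxy)phenyl]methanol, via aryllithium 23 (not isolated), via diaryl ketone 24 (not isolated)
Conditions: 17 (2.5 equiv), t-BuLi (5.0 equiv), THF, −78 °C; then 22 (1.0 equiv), −78 → 0 °C; H2O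
Reagents that add atoms: second equivalent of (4-bromophenoxy)triisopropylsilane 17, Brc1ccc(O[Si](C(C)C)(C(C)C)C(C)C)cc1
Why: Bromine–lithium exchange turns 17 into the aryllithium 23, one equivalent of which should convert the ester into ketone 24 and a second equivalent add to that ketone (double 1,2-addition), because neither 22 nor 24 is enolisable, the linear alkyne shields the carbonyl little, and the cold neutral quench avoids ionising the carbinol.

**Step 16**
Reactants: 25 {3-[(tert-butyldiphenylsilyloxy)methyl]-6-[4-(triisopropylsilyloxy)phenyl]-2-{[4-(triisopropylsilyloxy)phenyl]ethynyl}phenyl}bis[4-(triisopropylsilyloxy)phenyl]methanol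
Product: 27 selaginellin, via hexahydroxy carbinol 26 (not isolated)
Conditions: n-Bu4NF, AcOH, THF, 0 → 20 °C; then 0.1 M aq. HCl, EtOAc, 20 °C
Reagents that add atoms: none
Why: Acetic-acid-buffered fluoride removes all five silyl groups without generating free alkoxides next to the alkyne, and mild acid then ionises the bis(4-hydroxyphenyl)carbinol to a stabilised trityl cation that loses a phenolic proton to give the p-quinone methide (fuchsone-type dehydration).

**Compound list**
1 | methyl acetoacetate | COC(=O)CC(C)=O | starting material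
2 | benzyl chloromethyl ether | ClCOCc1ccccc1 | starting material
3 | methyl 5-(benzyloxy)-3-oxopentanoate | COC(=O)CC(=O)CCOCc1ccccc1 | intermediate
4 | methyl 5-hydroxy-3-oxopentanoate | COC(=O)CC(=O)CCO | intermediate
5 | methyl 5-(tert-butyldiphenylsilyloxy)-3-oxopentanoate | COC(=O)CC(=O)CCO[Si](c1ccccc1)(c1ccccc1)C(C)(C)C | intermediate
6 | methyl (E)-5-(tert-butyldiphenylsilyloxy)-3-(trimethylsilyloxy)pent-2-enoate | COC(=O)/C=C(/O[Si](C)(C)C)CCO[Si](c1ccccc1)(c1ccccc1)C(C)(C)C | intermediate
7 | (1Z,3Z)-5-(tert-butyldiphenylsilyloxy)-1-methoxy-1,3-bis(trimethylsilyloxy)penta-1,3-diene | CO/C(O[Si](C)(C)C)=C/C(O[Si](C)(C)C)=C/CO[Si](c1ccccc1)(c1ccccc1)C(C)(C)C | intermediate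
8 | 4-hydroxyacetophenone | CC(=O)c1ccc(O)cc1 | starting material
9 | 1-[4-(triisopropylsilyloxy)phenyl]ethanone | CC(=O)c1ccc(O[Si](C(C)C)(C(C)C)C(C)C)cc1 | intermediate
10 | ethyl formate | CCOC=O | starting material
11 | (Z)-3-hydroxy-1-[4-(triisopropylsilyloxy)phenyl]prop-2-en-1-one (enol form of the formyl ketone) | O=C(/C=C\O)c1ccc(O[Si](C(C)C)(C(C)C)C(C)C)cc1 | intermediate
12 | (Z)-1-[4-(triisopropylsilyloxy)phenyl]-3-(trimethylsilyloxy)prop-2-en-1-one | CC(C)[Si](Oc1ccc(C(=O)/C=C\O[Si](C)(C)C)cc1)(C(C)C)C(C)C | intermediate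
13 | open-chain enone adduct: trimethylsilyl ketene acetal of methyl (5Z)-4-[(tert-butyldiphenylsilyloxy)methyl]-3,7-dioxo-7-[4-(triisopropylsilyloxy)phenyl]hept-5-enoate, racemic at C4 | CO/C(O[Si](C)(C)C)=C/C(=O)C(CO[Si](c1ccccc1)(c1ccccc1)C(C)(C)C)/C=C\C(=O)c1ccc(O[Si](C(C)C)(C(C)C)C(C)C)cc1 | intermediate (not isolated)
14 | cyclic aldol: methyl 3-[(tert-butyldiphenylsilyloxy)methyl]-6-hydroxy-2-oxo-6-[4-(triisopropylsilyloxy)phenyl]cyclohex-4-ene-1-carboxylate, mixture of diastereomers, shown metal-free | COC(=O)C1C(=O)C(CO[Si](c2ccccc2)(c2ccccc2)C(C)(C)C)C=CC1(O)c1ccc(O[Si](C(C)C)(C(C)C)C(C)C)cc1 | intermediate (not isolated)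
15 | methyl 3-[(tert-butyldiphenylsilyloxy)methyl]-2-hydroxy-6-[4-(triisopropylsilyloxy)phenyl]benzoate | COC(=O)c1c(O)c(CO[Si](c2ccccc2)(c2ccccc2)C(C)(C)C)ccc1-c1ccc(O[Si](C(C)C)(C(C)C)C(C)C)cc1 | intermediate
16 | 4-bromophenol | Oc1ccc(Br)cc1 | starting material
17 | (4-bromophenoxy)triisopropylsilane | Brc1ccc(O[Si](C(C)C)(C(C)C)C(C)C)cc1 | intermediate
18 | ethynyltrimethylsilane | C#C[Si](C)(C)C | starting material
19 | triisopropyl{4-[(trimethylsilyl)ethynyl]phenoxy}silane | C[Si](C)(C)C#Cc1ccc(O[Si](C(C)C)(C(C)C)C(C)C)cc1 | intermediate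
20 | (4-ethynylphenoxy)triisopropylsilane | C#Cc1ccc(O[Si](C(C)C)(C(C)C)C(C)C)cc1 | intermediate
21 | methyl 3-[(tert-butyldiphenylsilyloxy)methyl]-6-[4-(triisopropylsilyloxy)phenyl]-2-(trifluoromethylsulfonyloxy)benzoate | COC(=O)c1c(OS(=O)(=O)C(F)(F)F)c(CO[Si](c2ccccc2)(c2ccccc2)C(C)(C)C)ccc1-c1ccc(O[Si](C(C)C)(C(C)C)C(C)C)cc1 | intermediate
22 | methyl 3-[(tert-butyldiphenylsilyloxy)methyl]-6-[4-(triisopropylsilyloxy)phenyl]-2-{[4-(triisopropylsilyloxy)phenyl]ethynyl}benzoate | COC(=O)c1c(C#Cc2ccc(O[Si](C(C)C)(C(C)C)C(C)C)cc2)c(CO[Si](c2ccccc2)(c2ccccc2)C(C)(C)C)ccc1-c1ccc(O[Si](C(C)C)(C(C)C)C(C)C)cc1 | intermediate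
23 | [4-(triisopropylsilyloxy)phenyl]lithium | [Li]c1ccc(O[Si](C(C)C)(C(C)C)C(C)C)cc1 | intermediate (not isolated)
24 | {3-[(tert-butyldiphenylsilyloxy)methyl]-6-[4-(triisopropylsilyloxy)phenyl]-2-{[4-(triisopropylsilyloxy)phenyl]ethynyl}phenyl}[4-(triisopropylsilyloxy)phenyl]methanone | O=C(c1ccc(O[Si](C(C)C)(C(C)C)C(C)C)cc1)c1c(C#Cc2ccc(O[Si](C(C)C)(C(C)C)C(C)C)cc2)c(CO[Si](c2ccccc2)(c2ccccc2)C(C)(C)C)ccc1-c1ccc(O[Si](C(C)C)(C(C)C)C(C)C)cc1 | intermediate (not isolated)
25 | {3-[(tert-butyldiphenylsilyloxy)methyl]-6-[4-(triisopropylsilyloxy)phenyl]-2-{[4-(triisopropylsilyloxy)phenyl]ethynyl}phenyl}bis[4-(triisopropylsilyloxy)phenyl]methanol | OC(c1ccc(O[Si](C(C)C)(C(C)C)C(C)C)cc1)(c1ccc(O[Si](C(C)C)(C(C)C)C(C)C)cc1)c1c(C#Cc2ccc(O[Si](C(C)C)(C(C)C)C(C)C)cc2)c(CO[Si](c2ccccc2)(c2ccccc2)C(C)(C)C)ccc1-c1ccc(O[Si](C(C)C)(C(C)C)C(C)C)cc1 | intermediate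
26 | {3-(hydroxymethyl)-6-(4-hydroxyphenyl)-2-[(4-hydroxyphenyl)ethynyl]phenyl}bis(4-hydroxyphenyl)methanol | OCc1ccc(-c2ccc(O)cc2)c(C(O)(c2ccc(O)cc2)c2ccc(O)cc2)c1C#Cc1ccc(O)cc1 | intermediate (not isolated)
27 | selaginellin, 4-{[3-(hydroxymethyl)-6-(4-hydroxyphenyl)-2-[(4-hydroxyphenyl)ethynyl]phenyl](4-hydroxyphenyl)methylidene}cyclohexa-2,5-dien-1-one | O=C1C=CC(=C(c2ccc(O)cc2)c2c(-c3ccc(O)cc3)ccc(CO)c2C#Cc2ccc(O)cc2)C=C1 | target

**Step count**
Total: 16 steps. Longest linear sequence: 10 steps (steps 1–5, 9, 13–16).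

**Steps most likely to fail, with fallbacks**

Step 9. The silyloxymethyl group at the diene terminus may be ionised or β-eliminated by TiCl4 before or after C–C bond formation. The diene may also be desilylated back to the β-keto ester faster than it adds, or its terminus may attack the ketone carbon and give the regioisomeric salicylate. The same fallback also bypasses any β-elimination in step 5.
Fallback, setting out from 12: the enone is condensed under the same TiCl4 conditions with the unsubstituted diene (Z)-1-methoxy-1,3-bis(trimethylsilyloxy)buta-1,3-diene F1 (from 1 by Me3SiCl/Et3N, then LiN(i-Pr)2/Me3SiCl). This should give methyl 2-hydroxy-6-[4-(triisopropylsilyloxy)phenyl]benzoate F2, with the same two ring bonds formed. Magnesium-mediated ortho-formylation (MgCl2, Et3N, paraformaldehyde, MeCN, reflux) at the only free ortho position of the phenol should give methyl 3-formyl-2-hydroxy-6-[4-(triisopropylsilyloxy)phenyl]benzoate F3. NaBH4 in THF/MeOH at 0 °C should reduce it to methyl 2-hydroxy-3-(hydroxymethyl)-6-[4-(triisopropylsilyloxy)phenyl]benzoate F4. Selective silylation of the primary alcohol (TBDPSCl, imidazole, CH2Cl2, 0 °C; the hydrogen-bonded salicylate OH reacts far more slowly) returns to the route at 15.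

Step 15. The first addition to the doubly ortho-substituted ester may be so slow that ester demethylation or carbolithiation of the alkyne competes. The addition may also stall at the hindered ketone, or the tertiary alkoxide may cyclise onto the neighbouring alkyne on warming.
Fallback, setting out from 22: reduction with i-Bu2AlH (CH2Cl2, −78 → 0 °C) should give {3-[(tert-butyldiphenylsilyloxy)methyl]-6-[4-(triisopropylsilyloxy)phenyl]-2-{[4-(triisopropylsilyloxy)phenyl]ethynyl}phenyl}methanol F5. MnO2 in CH2Cl2 should oxidise it to the corresponding benzaldehyde, 3-[(tert-butyldiphenylsilyloxy)methyl]-6-[4-(triisopropylsilyloxy)phenyl]-2-{[4-(triisopropylsilyloxy)phenyl]ethynyl}benzaldehyde F6. One equivalent of 23 at −78 °C adds to this far more reactive carbonyl to give the racemic secondary carbinol {3-[(tert-butyldiphenylsilyloxy)methyl]-6-[4-(triisopropylsilyloxy)phenyl]-2-{[4-(triisopropylsilyloxy)phenyl]ethynyl}phenyl}[4-(triisopropylsilyloxy)phenyl]methanol F7. Oxidation with 2-iodoxybenzoic acid in DMSO gives ketone 24, now isolated. Addition of the arylcerium reagent made from 23 and CeCl3 (THF, −78 °C), which is more nucleophilic and less basic than the aryllithium, returns to the route at 25.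

Step 16. Fluoride may turn the freed benzylic or tertiary hydroxyl into an alkoxide that adds 5-exo-dig to the ortho alkyne. Alternatively the acid stage may drive Friedel–Crafts closure of the trityl cation onto the C2 aryl ring (fluorene formation) instead of simple deprotonation.
Fallback, setting out from 25: the order of events is reversed. A catalytic amount of CF3CO2H in wet CH2Cl2 at 0 °C ionises the still fully silylated carbinol; the cation sheds one TIPS group from a para oxygen and should give the silyl-protected quinone methide 4-{{3-[(tert-butyldiphenylsilyloxy)methyl]-6-[4-(triisopropylsilyloxy)phenyl]-2-{[4-(triisopropylsilyloxy)phenyl]ethynyl}phenyl}[4-(triisopropylsilyloxy)phenyl]methylidene}cyclohexa-2,5-dien-1-one F8. The remaining four silyl ethers are then removed with HF·pyridine in THF/pyridine at 0 → 20 °C, an acidic fluoride source that never forms an alkoxide. This arrives directly at 27.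

**Further compounds**
F1 | step 9 | (Z)-1-methoxy-1,3-bis(trimethylsilyloxy)buta-1,3-diene | CO/C(O[Si](C)(C)C)=C/C(=C)O[Si](C)(C)C
F2 | step 9 | methyl 2-hydroxy-6-[4-(triisopropylsilyloxy)phenyl]benzoate | COC(=O)c1c(O)cccc1-c1ccc(O[Si](C(C)C)(C(C)C)C(C)C)cc1
F3 | step 9 | methyl 3-formyl-2-hydroxy-6-[4-(triisopropylsilyloxy)phenyl]benzoate | COC(=O)c1c(O)c(C=O)ccc1-c1ccc(O[Si](C(C)C)(C(C)C)C(C)C)cc1
F4 | step 9 | methyl 2-hydroxy-3-(hydroxymethyl)-6-[4-(triisopropylsilyloxy)phenyl]benzoate | COC(=O)c1c(O)c(CO)ccc1-c1ccc(O[Si](C(C)C)(C(C)C)C(C)C)cc1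
F5 | step 15 | {3-[(tert-butyldiphenylsilyloxy)methyl]-6-[4-(triisopropylsilyloxy)phenyl]-2-{[4-(triisopropylsilyloxy)phenyl]ethynyl}phenyl}methanol | OCc1c(C#Cc2ccc(O[Si](C(C)C)(C(C)C)C(C)C)cc2)c(CO[Si](c2ccccc2)(c2ccccc2)C(C)(C)C)ccc1-c1ccc(O[Si](C(C)C)(C(C)C)C(C)C)cc1
F6 | step 15 | 3-[(tert-butyldiphenylsilyloxy)methyl]-6-[4-(triisopropylsilyloxy)phenyl]-2-{[4-(triisopropylsilyloxy)phenyl]ethynyl}benzaldehyde | O=Cc1c(C#Cc2ccc(O[Si](C(C)C)(C(C)C)C(C)C)cc2)c(CO[Si](c2ccccc2)(c2ccccc2)C(C)(C)C)ccc1-c1ccc(O[Si](C(C)C)(C(C)C)C(C)C)cc1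
F7 | step 15 | {3-[(tert-butyldiphenylsilyloxy)methyl]-6-[4-(triisopropylsilyloxy)phenyl]-2-{[4-(triisopropylsilyloxy)phenyl]ethynyl}phenyl}[4-(triisopropylsilyloxy)phenyl]methanol (racemic) | OC(c1ccc(O[Si](C(C)C)(C(C)C)C(C)C)cc1)c1c(C#Cc2ccc(O[Si](C(C)C)(C(C)C)C(C)C)cc2)c(CO[Si](c2ccccc2)(c2ccccc2)C(C)(C)C)ccc1-c1ccc(O[Si](C(C)C)(C(C)C)C(C)C)cc1
F8 | step 16 | 4-{{3-[(tert-butyldiphenylsilyloxy)methyl]-6-[4-(triisopropylsilyloxy)phenyl]-2-{[4-(triisopropylsilyloxy)phenyl]ethynyl}phenyl}[4-(triisopropylsilyloxy)phenyl]methylidene}cyclohexa-2,5-dien-1-one | O=C1C=CC(=C(c2ccc(O[Si](C(C)C)(C(C)C)C(C)C)cc2)c2c(-c3ccc(O[Si](C(C)C)(C(C)C)C(C)C)cc3)ccc(CO[Si](c3ccccc3)(c3ccccc3)C(C)(C)C)c2C#Cc2ccc(O[Si](C(C)C)(C(C)C)C(C)C)cc2)C=C1
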